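## Structural features

The target joins two flavonoid units through one shared ring. A 4-arylflavan-3-ol (benzo ring A, pyran ring C, catechol ring B) is bonded at C4 to the pyrogallol ring E, and ring E is also the 2-aryl group of a 3,7-dihydroxyflavone (benzo ring D, pyranone ring F). On ring E the carbon bearing flavan C4 lies between the carbon bearing flavonol C2 and a hydroxylated carbon, so the C4–aryl bond has two ortho neighbours; the three E-ring hydroxyls are contiguous. Ring C carries three adjacent stereocentres, C2 (R), C3 (S) and C4 (S). The aryl on C2, the hydroxyl on C3 and the aryl on C4 are all-trans (2,3-trans, 3,4-trans), with the two aryl groups cis to each other. Fragile features are the eight phenolic hydroxyls (an air-sensitive pyrogallol and a catechol among them), the flavonol enol, the benzylic C2–O1 bond and the doubly benzylic C4–H; these exclude strong acid, strong oxidants and harsh deprotection late in the route. The real difficulty is the congested, configurationally defined C4 centre, not the flavonol. The key step uses the fact that ring A is a resorcinol: C4a is para to the 7-hydroxyl and ortho to the oxygen that becomes O1, which is the most nucleophilic carbon of resorcinol, while C2, C3 and C4 with rings B and E form the three-carbon chain of a chalcone. Because the target is all-trans, C2 and C3 can be relayed from C4 once ring C exists as an enol ether.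

## Logic of the disconnections

**24 ⇒ 23.** The eight benzylic C–O bonds of the protecting groups are cut (seven aryl benzyl ethers and the secondary benzyl ether on O3 of ring C). The free polyphenol is too oxidisable and too polar to carry, and a single protecting-group type allows one neutral final step. Everything before 24 becomes lipophilic and stable to base. The forward step must remove all eight groups without opening ring C at C2–O1 and without reducing the C2=C3 bond of ring F.

**23 ⇒ 21.** O1–C2 of ring F and the C3–OH bond of ring F are cut. Oxidative cyclisation of a 2'-hydroxychalcone gives the flavonol oxidation level directly. Ring F and its hydroxyl disappear and 21 is an open enone. The forward step must close the six-membered ring rather than the five-membered aurone although ring E carries a bulky ortho substituent, and alkaline peroxide must leave the fully etherified flavan alone.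

**21 ⇒ 18 + 19.** The Cα=Cβ bond of the enone is cut (aldol condensation). Ring D arrives as the purchasable ketone 19, and the chiral half is reduced to the aldehyde 18. The forward step needs a hindered aldehyde to condense under base that does not touch C4, and O3 must be masked, since a free O3 would close a six-membered lactol onto the formyl group.

**18 ⇒ 15 ⇒ 14.** The C–CHO bond on ring E is cut back to C–Br, and then the two O–benzyl bonds on O3 and O7 are cut. Bromine is the smallest inert placeholder for this carbon and survives everything before it. Etherifying both hydroxyls in one operation removes every acidic proton before the organolithium step. 14 then holds all three stereocentres with bromine as the only handle. The forward step needs halogen–lithium exchange to outrun deprotonation at the benzylic positions.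

**14 ⇒ 12.** The C3–O and C2–H bonds are cut (retro-hydroboration). Syn addition of H and OH across C2=C3 on the face opposite the C4 aryl gives exactly the all-trans array. Two stereocentres are removed and only C4 remains. The forward step needs boron at C3, attack anti to the C4 aryl, and an organoborane that does not eliminate the ring oxygen.

**12 ⇒ 8 + 9.** C4–C4a and O1–C2 are cut. The nucleophilic carbon of 9 and its neighbouring hydroxyl map onto C4a and O1, and the enone 8 supplies C2–C3–C4 with rings B and E already in place. Ring C and the last stereocentre vanish, leaving an achiral enone and a symmetric phenol. The forward step needs enantiofacial control at a β-carbon bearing a 2,6-disubstituted aryl ring, C- over O-alkylation, and mono-alkylation of 9.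

**8 ⇒ 5 + 6.** The Cα=Cβ bond is cut (aldol condensation). Ring B arrives as the purchasable ketone 6 and ring E as the aldehyde 5. The forward step needs a hindered, non-enolisable aldehyde to condense cleanly.

**5 ⇒ 4 ⇒ 3 ⇒ 1.** The three O–benzyl bonds are cut, the oxygens are traced back to methyl ethers, and the C–CHO bond is cut. Formylation is placed at the methyl ether stage because the Lewis acid it needs would attack benzyl ethers. 1 has only one kind of free ring position, so a single isomer results. The forward steps need complete demethylation without touching CHO or Br, and exhaustive benzylation of an air-sensitive triol.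

## Other disconnections considered

**Alternative 1:** *Cut:* C4a–C4, C4–C3 and O1–C2 of ring F, leading back to the iodophenol A3, carbon monoxide and the terminal alkyne A2 on ring E of the fully benzylated flavan. *Forward:* carbonylative Sonogashira coupling of A3 with A2 (PdCl2(PPh3)2, Et3N, CO), the ynone closing by attack of the phenol to give flavone A1; A1 would still need hydroxylation at C3 and hydrogenolysis. *In favour:* it is convergent and builds ring F under mild amine base. A2 could come from 15 without any organolithium, and alkaline peroxide is avoided. *Against:* it leaves the C4 problem untouched, so it competes only with steps 8 to 10. The alkyne sits beside the bulky flavanyl group, five-membered (aurone) closure competes with six-membered closure, and the flavone oxidation level costs an extra C3 oxidation on a substrate rich in benzylic C–H bonds. *Comparison:* structurally both plans build ring F last on the same flavan. Mechanistically, palladium catalysis replaces aldol and peroxide chemistry, and this is the better of the two in functional-group tolerance. In step count it is estimated one step longer from 15 (alkyne installation, annulation, C3 hydroxylation, hydrogenolysis against formylation, condensation, oxidative cyclisation, hydrogenolysis). It is the equal of the chosen plan in convergence.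

**Alternative 2:** *Cut:* C3–C4 of ring C, with a temporary ester bond from O3 to the carbonyl on ring E, leading back to the diarylmethane ester A5 and the α-silyloxy aldehyde A6. *Forward:* lithiation of A5 at the doubly benzylic CH2 (LiN(i-Pr)2, −78 °C), addition to A6 and lactonisation of the alkoxide onto the ester to give the trans dihydroisocoumarin A4. Desilylation, closure of ring C by metal-catalysed C–O coupling of the C2 hydroxyl onto the aryl chloride, and partial reduction of the lactone would follow. *In favour:* the absolute configuration comes from one pre-formed stereocentre in A6, with no asymmetric catalysis at the crowded C4. The lactone protects O3 and the ring E carbonyl together and favours the 3,4-trans arrangement, turning the O3/carbonyl proximity that forces a protection step in the chosen route into an asset. *Against:* A6 is an α-aryl-α-silyloxy aldehyde and is prone to racemisation under the basic conditions. Two stereocentres form at once and both the facial selectivity on A6 and the configuration at the carbanion must go the right way. The later C–O coupling of a secondary benzylic alcohol with an electron-rich aryl chloride is demanding, with oxidation to the ketone as a competing path. *Comparison:* structurally it closes ring C last through O1–C8a instead of using the innate nucleophilicity of the resorcinol. Mechanistically it uses stoichiometric carbanion chemistry instead of catalysis. It is estimated four to six steps longer, counting the preparation of A5 and A6. It is the better plan in independence from an enantioselective reaction at a doubly ortho-substituted centre, and the equal in securing the 3,4-trans relationship.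

**Alternative 3:** *Cut:* O1–C8a, traced back by removal of the inserted oxygen from chromanone A7 to the 3-arylindanone A8. *Forward:* a peracid converts A8 into A7 by Baeyer–Villiger aryl migration, with C4 untouched. Addition of the ring B aryl-metal to the lactone and dehydration would then reach the 4H-chromene stage of the chosen route. *In favour:* the position of O1 is fixed by the ketone and not by site selectivity on a phenol. C4 in A7 is β to the carbonyl and configurationally robust. No free phenol is carried, and 3-arylindanones are accessible in enantioenriched form by established conjugate-addition chemistry. *Against:* the aryl group to be installed on A8 is the same 2,6-disubstituted ring E, so the steric problem is moved and not removed, and its bromine is a liability for rhodium or palladium catalysis. The 6-alkoxyindanone pattern is the opposite of what an electrophilic ring closure para to the alkoxy group would give. The migrating aryl carbon is meta to the benzyloxy group, so methylene migration can compete. The peracid may attack the electron-rich rings, and the aryl-metal can add twice to the lactone. *Comparison:* structurally it reaches the same chromene by a longer detour. Mechanistically, oxygen insertion replaces C–C and C–O formation in one catalytic event. It is estimated five to six steps for what step 5 does in one. It is the better plan in certainty of the O1 position and in configurational stability of the intermediate, and the equal in sharing the same endgame.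

Key step: step 5

Remark: the ring E substitution of 8 (bromine on the carbon that later bears the flavonol, the enone on the carbon that becomes attached to C4) and the (4S) configuration of 12 were checked atom by atom against 24 and map onto it correctly, so neither skeleton needs correction.

Remark: the precursor pair is used unchanged, with 9 unprotected and in excess; the design changes lie around it: formylation before demethylation and benzylation on the way to 5, and one double benzylation after hydroboration so that no free O3 meets the aldehyde.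

Remark: 6 and 19 are taken as catalogue compounds; the ligand enantiomer (from L- or D-pipecolic acid) that leads to (4S)-12 is assumed to be identified in a short screen.

## Route

**Step 1**
Reactants: 1 5-bromo-1,2,3-trimethoxybenzene
Product: 3 6-bromo-2,3,4-trimethoxybenzaldehyde, via α-chloro ether 2 (not isolated)
Conditions: Cl2CHOMe (1.5 equiv), TiCl4 (2.2 equiv), CH2Cl2, −78 → 0 °C; then ice-water
Reagents that add atoms: dichloromethyl methyl ether, COC(Cl)Cl; water, O
Why: Rieche formylation: the chloro(methoxy)carbenium ion attacks the only kind of free ring position (C4 and C6 are equivalent, each para to one methoxy and ortho to another), and 2 is hydrolysed on work-up. Formylating the methyl ether keeps TiCl4 away from benzyl ethers.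

**Step 2**
Reactants: 3 6-bromo-2,3,4-trimethoxybenzaldehyde
Product: 4 6-bromo-2,3,4-trihydroxybenzaldehyde
Conditions: BBr3 (5 equiv), CH2Cl2, −78 °C → rt; then H2O, 0 °C
Reagents that add atoms: none
Why: Lewis acid ether cleavage: boron binds each methoxy oxygen and bromide attacks the methyl group, and the aryl bromide and the aldehyde should survive; an excess is used because the carbonyl and the phenoxides also bind boron.

**Step 3**
Reactants: 4 6-bromo-2,3,4-trihydroxybenzaldehyde
Product: 5 6-bromo-2,3,4-tris(benzyloxy)benzaldehyde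
Conditions: BnBr (3.6 equiv), K2CO3 (5 equiv), DMF, 60 °C, argon
Reagents that add atoms: benzyl bromide, BrCc1ccccc1
Why: Williamson etherification of the three phenols; the hydroxyl hydrogen-bonded to the aldehyde reacts last, hence the excess and gentle heating, and argon protects the pyrogallol until it is capped.

**Step 4**
Reactants: 5 6-bromo-2,3,4-tris(benzyloxy)benzaldehyde; 6 3',4'-bis(benzyloxy)acetophenone
Product: 8 (E)-3-[6-bromo-2,3,4-tris(benzyloxy)phenyl]-1-[3,4-bis(benzyloxy)phenyl]prop-2-en-1-one, via aldol adduct 7 (not isolated)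
Conditions: KOH (aq, 3 equiv), EtOH/THF (2:1), rt → 40 °C
Reagents that add atoms: none
Why: Claisen–Schmidt condensation: the enolate of 6 adds to the non-enolisable aldehyde 5 and E1cB loss of water from 7 gives the conjugated enone, the (E) isomer being the thermodynamic one.

**Step 5**
Reactants: 8 (E)-3-[6-bromo-2,3,4-tris(benzyloxy)phenyl]-1-[3,4-bis(benzyloxy)phenyl]prop-2-en-1-one; 9 resorcinol
Product: 12 (4S)-4-[6-bromo-2,3,4-tris(benzyloxy)phenyl]-2-[3,4-bis(benzyloxy)phenyl]-4H-chromen-7-ol, via ketone adduct 10 (not isolated), via cyclic hemiketal 11 (not isolated)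
Conditions: Sc(OTf)3 (10 mol %), chiral N,N′-dioxide ligand (pipecolic acid-derived, 2,6-diisopropylanilide arms, 11 mol %), 9 (3 equiv), 4 Å MS, CH2Cl2/EtOAc (4:1), 35 °C; then CSA (5 mol %), rt
Reagents that add atoms: none
Why: The scandium triflate–ligand complex binds the carbonyl oxygen of the s-cis enone 8 and lowers its LUMO; 9 attacks the β-carbon through C4 (ortho to one hydroxyl and para to the other, the two such carbons being equivalent by symmetry), and rearomatisation with protonation of the scandium enolate gives ketone 10. The closest known reaction type is the chiral Lewis acid-catalysed Friedel–Crafts conjugate addition of naphthols and electron-rich phenols to enones with cyclodehydration to 4-aryl-4H-chromenes. Ring C closes by 6-exo-trig addition of the ortho hydroxyl to the activated ketone (hemiketal 11), and acid-promoted loss of water through the 2-aryl-stabilised oxocarbenium ion, with loss of H3, leaves the enol ether 12. The one lasting stereocentre, C4, is set in the C–C bond-forming event under catalyst control: the amide arms of the ligand shield one face of the β-carbon, and the ligand enantiomer is chosen to give (4S); the hemiketal centre at C2 is lost on dehydration. The step needs C- over O-alkylation (the oxa-Michael adduct reverts under Lewis acid, the C-adduct does not), attack at C4 and not at the hindered C2 of 9, mono- over bis-alkylation (secured by the excess of 9) and 1,4- over 1,2-addition. The symmetry of 9 makes the site of ring closure unambiguous and leaves O7 free, and the sieves take up the water so that the enol ether is not hydrolysed back to 11.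

**Step 6**
Reactants: 12 (4S)-4-[6-bromo-2,3,4-tris(benzyloxy)phenyl]-2-[3,4-bis(benzyloxy)phenyl]-4H-chromen-7-ol
Product: 14 (2R,3S,4S)-4-[6-bromo-2,3,4-tris(benzyloxy)phenyl]-2-[3,4-bis(benzyloxy)phenyl]chromane-3,7-diol, via alkylborane 13 (not isolated)
Conditions: BH3·THF (3.5 equiv), THF, 0 °C → rt; then NaOH (3 M aq), H2O2 (30 %), 0 °C → rt
Reagents that add atoms: hydrogen peroxide, OO
Why: Hydroboration–oxidation of the enol ether: boron goes to C3 (β to O1 and remote from the 2-aryl group) and borane adds syn from the face opposite the C4 aryl group; oxidation with retention then places the 3-hydroxyl trans to the C4 aryl and H2 cis to that hydroxyl, which is the all-trans (2R,3S,4S) array. The phenol consumes one B–H and is released on work-up.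

**Step 7**
Reactants: 14 (2R,3S,4S)-4-[6-bromo-2,3,4-tris(benzyloxy)phenyl]-2-[3,4-bis(benzyloxy)phenyl]chromane-3,7-diol
Product: 15 (2R,3S,4S)-3,7-bis(benzyloxy)-4-[6-bromo-2,3,4-tris(benzyloxy)phenyl]-2-[3,4-bis(benzyloxy)phenyl]chromane
Conditions: NaH (3 equiv), BnBr (2.6 equiv), n-Bu4NI (cat.), DMF, 0 °C → rt
Reagents that add atoms: benzyl bromide, BrCc1ccccc1
Why: Williamson etherification of the phenoxide and the secondary alkoxide in one operation; it removes both acidic protons before the organolithium step and prevents O3 from closing a six-membered lactol onto the aldehyde made next. No stereocentre is touched.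

**Step 8**
Reactants: 15 (2R,3S,4S)-3,7-bis(benzyloxy)-4-[6-bromo-2,3,4-tris(benzyloxy)phenyl]-2-[3,4-bis(benzyloxy)phenyl]chromane
Product: 18 3,4,5-tris(benzyloxy)-2-{(2R,3S,4S)-3,7-bis(benzyloxy)-2-[3,4-bis(benzyloxy)phenyl]chroman-4-yl}benzaldehyde, via aryllithium 16 (not isolated), via lithium hemiaminal alkoxide 17 (not isolated)
Conditions: n-BuLi (1.15 equiv), THF, −78 °C; then DMF (5 equiv), −78 → 0 °C; then NH4Cl (aq)
Reagents that add atoms: N,N-dimethylformamide, CN(C)C=O
Why: Bromine–lithium exchange is faster at −78 °C than deprotonation of any benzylic position, and the aryllithium 16 adds to DMF to give the tetrahedral adduct 17, which collapses to the aldehyde only on work-up, so no second addition can occur.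

**Step 9**
Reactants: 18 3,4,5-tris(benzyloxy)-2-{(2R,3S,4S)-3,7-bis(benzyloxy)-2-[3,4-bis(benzyloxy)phenyl]chroman-4-yl}benzaldehyde; 19 4'-benzyloxy-2'-hydroxyacetophenone
Product: 21 (E)-1-[4-(benzyloxy)-2-hydroxyphenyl]-3-{3,4,5-tris(benzyloxy)-2-[(2R,3S,4S)-3,7-bis(benzyloxy)-2-[3,4-bis(benzyloxy)phenyl]chroman-4-yl]phenyl}prop-2-en-1-one, via aldol adduct 20 (not isolated)
Conditions: KOH (50 % aq, 10 equiv), EtOH/THF (1:1), rt
Reagents that add atoms: none
Why: Claisen–Schmidt condensation of the phenoxide-enolate of 19 with the non-enolisable aldehyde 18, followed by E1cB dehydration of 20 to the (E)-2'-hydroxychalcone; the C4 methine and the ether-protected ring C are inert to hydroxide.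

**Step 10**
Reactants: 21 (E)-1-[4-(benzyloxy)-2-hydroxyphenyl]-3-{3,4,5-tris(benzyloxy)-2-[(2R,3S,4S)-3,7-bis(benzyloxy)-2-[3,4-bis(benzyloxy)phenyl]chroman-4-yl]phenyl}prop-2-en-1-one
Product: 23 7-(benzyloxy)-3-hydroxy-2-{3,4,5-tris(benzyloxy)-2-[(2R,3S,4S)-3,7-bis(benzyloxy)-2-[3,4-bis(benzyloxy)phenyl]chroman-4-yl]phenyl}-4H-chromen-4-one, via dihydroflavonol 22 (not isolated)
Conditions: H2O2 (30 %, 6 equiv), NaOH (2 M aq), MeOH/THF (1:1), 0 °C → rt
Reagents that add atoms: hydrogen peroxide, OO
Why: Algar–Flynn–Oyamada oxidation: the phenoxide closes the six-membered ring at the β-carbon while the α-carbon is hydroxylated by hydroperoxide, and 22 is oxidised further to the flavonol; the absence of a 6'-substituent on the ketone ring favours the flavonol over the aurone.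

**Step 11**
Reactants: 23 7-(benzyloxy)-3-hydroxy-2-{3,4,5-tris(benzyloxy)-2-[(2R,3S,4S)-3,7-bis(benzyloxy)-2-[3,4-bis(benzyloxy)phenyl]chroman-4-yl]phenyl}-4H-chromen-4-one
Product: 24 2-{2-[(2R,3S,4S)-2-(3,4-dihydroxyphenyl)-3,7-dihydroxychroman-4-yl]-3,4,5-trihydroxyphenyl}-3,7-dihydroxy-4H-chromen-4-one (target)
Conditions: H2 (1 atm), Pd(OH)2/C, THF/MeOH (1:1), rt; filtration under argon
Reagents that add atoms: none
Why: Catalytic hydrogenolysis of seven aryl benzyl ethers and one secondary alkyl benzyl ether; at one atmosphere and room temperature the flavonol double bond and the ring C C2–O1 bond should be spared, and no stereocentre is involved.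

## Compound list

1 | 5-bromo-1,2,3-trimethoxybenzene | COc1cc(Br)cc(OC)c1OC | starting material
2 | 1-bromo-2-[chloro(methoxy)methyl]-3,4,5-trimethoxybenzene (α-chloro ether, racemic) | COC(Cl)c1c(Br)cc(OC)c(OC)c1OC | intermediate
3 | 6-bromo-2,3,4-trimethoxybenzaldehyde | O=Cc1c(Br)cc(OC)c(OC)c1OC | intermediate
4 | 6-bromo-2,3,4-trihydroxybenzaldehyde | O=Cc1c(Br)cc(O)c(O)c1O | intermediate
5 | 6-bromo-2,3,4-tris(benzyloxy)benzaldehyde | O=Cc1c(Br)cc(OCc9ccccc9)c(OCc9ccccc9)c1OCc9ccccc9 | intermediate
6 | 3',4'-bis(benzyloxy)acetophenone | CC(=O)c1ccc(OCc9ccccc9)c(OCc9ccccc9)c1 | starting material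
7 | 3-[6-bromo-2,3,4-tris(benzyloxy)phenyl]-1-[3,4-bis(benzyloxy)phenyl]-3-hydroxypropan-1-one (aldol adduct, racemic) | O=C(CC(O)c1c(Br)cc(OCc9ccccc9)c(OCc9ccccc9)c1OCc9ccccc9)c1ccc(OCc9ccccc9)c(OCc9ccccc9)c1 | intermediate
8 | (E)-3-[6-bromo-2,3,4-tris(benzyloxy)phenyl]-1-[3,4-bis(benzyloxy)phenyl]prop-2-en-1-one | O=C(/C=C/c1c(Br)cc(OCc9ccccc9)c(OCc9ccccc9)c1OCc9ccccc9)c1ccc(OCc9ccccc9)c(OCc9ccccc9)c1 | intermediate
9 | resorcinol | Oc1cccc(O)c1 | starting material
10 | (3S)-3-[6-bromo-2,3,4-tris(benzyloxy)phenyl]-1-[3,4-bis(benzyloxy)phenyl]-3-(2,4-dihydroxyphenyl)propan-1-one | Brc1cc(OCc9ccccc9)c(OCc9ccccc9)c(OCc9ccccc9)c1[C@@H](CC(=O)c1ccc(OCc9ccccc9)c(OCc9ccccc9)c1)c1ccc(O)cc1O | intermediate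
11 | (4S)-4-[6-bromo-2,3,4-tris(benzyloxy)phenyl]-2-[3,4-bis(benzyloxy)phenyl]chromane-2,7-diol (C2 epimers) | Brc1cc(OCc9ccccc9)c(OCc9ccccc9)c(OCc9ccccc9)c1[C@@H]1c2ccc(O)cc2OC(O)(c2ccc(OCc9ccccc9)c(OCc9ccccc9)c2)C1 | intermediate
12 | (4S)-4-[6-bromo-2,3,4-tris(benzyloxy)phenyl]-2-[3,4-bis(benzyloxy)phenyl]-4H-chromen-7-ol | Brc1cc(OCc9ccccc9)c(OCc9ccccc9)c(OCc9ccccc9)c1[C@@H]1c2ccc(O)cc2OC(c2ccc(OCc9ccccc9)c(OCc9ccccc9)c2)=C1 | intermediate
13 | 3-boryl-7-(boryloxy)flavan from 12: BH2 on C3 cis to H2 and trans to the C4 aryl, configuration at C2 and C4 as in 14 | Brc1cc(OCc9ccccc9)c(OCc9ccccc9)c(OCc9ccccc9)c1[C@@H]1c2ccc(OB)cc2O[C@H](c2ccc(OCc9ccccc9)c(OCc9ccccc9)c2)[C@H]1B | intermediate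
14 | (2R,3S,4S)-4-[6-bromo-2,3,4-tris(benzyloxy)phenyl]-2-[3,4-bis(benzyloxy)phenyl]chromane-3,7-diol | Brc1cc(OCc9ccccc9)c(OCc9ccccc9)c(OCc9ccccc9)c1[C@@H]1c2ccc(O)cc2O[C@H](c2ccc(OCc9ccccc9)c(OCc9ccccc9)c2)[C@H]1O | intermediate
15 | (2R,3S,4S)-3,7-bis(benzyloxy)-4-[6-bromo-2,3,4-tris(benzyloxy)phenyl]-2-[3,4-bis(benzyloxy)phenyl]chromane | Brc1cc(OCc9ccccc9)c(OCc9ccccc9)c(OCc9ccccc9)c1[C@@H]1c2ccc(OCc9ccccc9)cc2O[C@H](c2ccc(OCc9ccccc9)c(OCc9ccccc9)c2)[C@H]1OCc9ccccc9 | intermediate
16 | aryllithium from 15 (Li in place of Br, (2R,3S,4S)) | [Li]c1cc(OCc9ccccc9)c(OCc9ccccc9)c(OCc9ccccc9)c1[C@@H]1c2ccc(OCc9ccccc9)cc2O[C@H](c2ccc(OCc9ccccc9)c(OCc9ccccc9)c2)[C@H]1OCc9ccccc9 | intermediate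
17 | lithium (dimethylamino)(aryl)methoxide from 16 and DMF ((2R,3S,4S) flavan, hemiaminal carbon unspecified) | [Li]OC(N(C)C)c1cc(OCc9ccccc9)c(OCc9ccccc9)c(OCc9ccccc9)c1[C@@H]1c2ccc(OCc9ccccc9)cc2O[C@H](c2ccc(OCc9ccccc9)c(OCc9ccccc9)c2)[C@H]1OCc9ccccc9 | intermediate
18 | 3,4,5-tris(benzyloxy)-2-{(2R,3S,4S)-3,7-bis(benzyloxy)-2-[3,4-bis(benzyloxy)phenyl]chroman-4-yl}benzaldehyde | O=Cc1cc(OCc9ccccc9)c(OCc9ccccc9)c(OCc9ccccc9)c1[C@@H]1c2ccc(OCc9ccccc9)cc2O[C@H](c2ccc(OCc9ccccc9)c(OCc9ccccc9)c2)[C@H]1OCc9ccccc9 | intermediate
19 | 4'-benzyloxy-2'-hydroxyacetophenone | CC(=O)c1ccc(OCc9ccccc9)cc1O | starting material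
20 | β-hydroxy ketone from 18 and 19 (aldol adduct, carbinol carbon unspecified, flavan (2R,3S,4S)) | O=C(CC(O)c1cc(OCc9ccccc9)c(OCc9ccccc9)c(OCc9ccccc9)c1[C@@H]1c2ccc(OCc9ccccc9)cc2O[C@H](c2ccc(OCc9ccccc9)c(OCc9ccccc9)c2)[C@H]1OCc9ccccc9)c1ccc(OCc9ccccc9)cc1O | intermediate
21 | (E)-1-[4-(benzyloxy)-2-hydroxyphenyl]-3-{3,4,5-tris(benzyloxy)-2-[(2R,3S,4S)-3,7-bis(benzyloxy)-2-[3,4-bis(benzyloxy)phenyl]chroman-4-yl]phenyl}prop-2-en-1-one | O=C(/C=C/c1cc(OCc9ccccc9)c(OCc9ccccc9)c(OCc9ccccc9)c1[C@@H]1c2ccc(OCc9ccccc9)cc2O[C@H](c2ccc(OCc9ccccc9)c(OCc9ccccc9)c2)[C@H]1OCc9ccccc9)c1ccc(OCc9ccccc9)cc1O | intermediate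
22 | 7-(benzyloxy)-3-hydroxyflavanone (dihydroflavonol) carrying the benzylated (2R,3S,4S)-flavanyl ring E; new C2 and C3 of the flavanone unspecified | O=C1C(O)C(c2cc(OCc9ccccc9)c(OCc9ccccc9)c(OCc9ccccc9)c2[C@@H]2c3ccc(OCc9ccccc9)cc3O[C@H](c3ccc(OCc9ccccc9)c(OCc9ccccc9)c3)[C@H]2OCc9ccccc9)Oc2cc(OCc9ccccc9)ccc12 | intermediate
23 | 7-(benzyloxy)-3-hydroxy-2-{3,4,5-tris(benzyloxy)-2-[(2R,3S,4S)-3,7-bis(benzyloxy)-2-[3,4-bis(benzyloxy)phenyl]chroman-4-yl]phenyl}-4H-chromen-4-one | O=c1c(O)c(-c2cc(OCc9ccccc9)c(OCc9ccccc9)c(OCc9ccccc9)c2[C@@H]2c3ccc(OCc9ccccc9)cc3O[C@H](c3ccc(OCc9ccccc9)c(OCc9ccccc9)c3)[C@H]2OCc9ccccc9)oc2cc(OCc9ccccc9)ccc12 | intermediate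
24 | 2-{2-[(2R,3S,4S)-2-(3,4-dihydroxyphenyl)-3,7-dihydroxychroman-4-yl]-3,4,5-trihydroxyphenyl}-3,7-dihydroxy-4H-chromen-4-one | O=c1c(O)c(-c2cc(O)c(O)c(O)c2[C@@H]2c3ccc(O)cc3O[C@H](c3ccc(O)c(O)c3)[C@H]2O)oc2cc(O)ccc12 | target

## Step count and risk

Total step count: 11. Longest linear sequence: 11 steps (1 → 24; 6, 9 and 19 are bought).

**Step 5 (key step).** The most likely failure is a sluggish conjugate addition with poor facial selectivity. The β-carbon of 8 carries an aryl ring with bromine and benzyloxy in both ortho positions; this ring must twist out of the enone plane and then shields both faces. The electron-rich aryl ketone is also a weak acceptor, so an unselective background reaction or a second alkylation of 9 may compete with the ligand-controlled path.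

Fallback (resolution in place of asymmetric catalysis): setting out from 8 and 9, the annulation is forced with ligand-free Sc(OTf)3 (20 mol %) in MeCN at 60 °C. This should give 12 as the racemate, that is together with the (4R)-enantiomer of 12 F1. Hydroboration–oxidation as in step 6 should then give 14 together with the (2S,3R,4R)-enantiomer of 14 F2, both all-trans. Acylation of both hydroxyls with (1S)-camphanic chloride (pyridine, DMAP, CH2Cl2) gives two diastereomers, the bis-camphanate of 14 F3 and the bis-camphanate of F2 F4; the ester on O3 sits directly beside the stereocentres. They are separated by crystallisation or chromatography, and LiOH in THF/MeOH/H2O cleaves F3 to 14, where the route is rejoined. At most half of the material can be carried on this way.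

**Step 6.** The most likely failure is β-elimination of the organoborane with opening of ring C, since boron on C3 lies anti-periplanar to the C2–O1 bond and the leaving group is a phenoxide. Incomplete facial control on the trisubstituted enol ether is the second concern.

Fallback (epoxidation and ionic reduction in place of hydroboration): setting out from 12, the phenol is benzylated (BnBr, K2CO3, acetone) to the 7-O-benzyl ether of 12 F5. Dimethyldioxirane in CH2Cl2/MeOH at −40 °C should epoxidise the enol ether anti to the C4 aryl group, and methanol should open the epoxide at C2 to the 2-methoxyflavan-3-ol F6 (C2 epimers). Et3SiH with BF3·OEt2 at −78 °C should ionise F6 to the 2-aryl oxocarbenium ion and deliver hydride axially, so that both aryl groups end up equatorial (2,4-cis), giving the 7-O-benzyl ether of 14 F7. NaH and BnBr then give 15, where the route is rejoined.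

**Step 10.** The most likely failure is diversion to the aurone by five-membered closure, or stalling at 22. The flavanyl group ortho to the enone on ring E twists the β-aryl out of conjugation and hinders attack at the β-carbon.

Fallback (ring closure and C3 oxidation as separate operations): setting out from 21, I2 (10 mol %) in DMSO at 120 °C should cyclise and dehydrogenate the chalcone to the flavone F8 (the same compound as A1). Dimethyldioxirane in acetone/CH2Cl2 should epoxidise its C2=C3 bond to the 2,3-epoxyflavanone F9, which TsOH (cat.) isomerises to 23, where the route is rejoined.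

**Step 11.** The most likely failures are incomplete cleavage of the hindered secondary benzyl ether on O3, over-reduction on prolonged exposure (hydrogenolysis of the benzylic C2–O1 bond of ring C), and air oxidation of the pyrogallol during isolation.

Fallback (Lewis acid dealkylation in place of hydrogenolysis): setting out from 23, BCl3 with pentamethylbenzene as cation scavenger in CH2Cl2 at −78 °C should remove all eight benzyl groups without hydrogen and arrive at 24 directly; no new compound lies on the way.

## Further compounds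

F1 | step 5 | (4R)-4-[6-bromo-2,3,4-tris(benzyloxy)phenyl]-2-[3,4-bis(benzyloxy)phenyl]-4H-chromen-7-ol (enantiomer of 12) | Brc1cc(OCc9ccccc9)c(OCc9ccccc9)c(OCc9ccccc9)c1[C@H]1c2ccc(O)cc2OC(c2ccc(OCc9ccccc9)c(OCc9ccccc9)c2)=C1
F2 | step 5 | (2S,3R,4R)-4-[6-bromo-2,3,4-tris(benzyloxy)phenyl]-2-[3,4-bis(benzyloxy)phenyl]chromane-3,7-diol (enantiomer of 14) | Brc1cc(OCc9ccccc9)c(OCc9ccccc9)c(OCc9ccccc9)c1[C@H]1c2ccc(O)cc2O[C@@H](c2ccc(OCc9ccccc9)c(OCc9ccccc9)c2)[C@@H]1O
F3 | step 5 | 3,7-bis[(1S,4R)-camphanate] of 14 | Brc1cc(OCc9ccccc9)c(OCc9ccccc9)c(OCc9ccccc9)c1[C@@H]1c2ccc(OC(=O)[C@@]34CC[C@@](C)(C(=O)O3)C4(C)C)cc2O[C@H](c2ccc(OCc9ccccc9)c(OCc9ccccc9)c2)[C@H]1OC(=O)[C@@]23CC[C@@](C)(C(=O)O2)C3(C)C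
F4 | step 5 | 3,7-bis[(1S,4R)-camphanate] of F2 | Brc1cc(OCc9ccccc9)c(OCc9ccccc9)c(OCc9ccccc9)c1[C@H]1c2ccc(OC(=O)[C@@]34CC[C@@](C)(C(=O)O3)C4(C)C)cc2O[C@@H](c2ccc(OCc9ccccc9)c(OCc9ccccc9)c2)[C@@H]1OC(=O)[C@@]23CC[C@@](C)(C(=O)O2)C3(C)C
F5 | step 6 | (4S)-7-(benzyloxy)-4-[6-bromo-2,3,4-tris(benzyloxy)phenyl]-2-[3,4-bis(benzyloxy)phenyl]-4H-chromene | Brc1cc(OCc9ccccc9)c(OCc9ccccc9)c(OCc9ccccc9)c1[C@@H]1c2ccc(OCc9ccccc9)cc2OC(c2ccc(OCc9ccccc9)c(OCc9ccccc9)c2)=C1
F6 | step 6 | (3S,4S)-7-(benzyloxy)-4-[6-bromo-2,3,4-tris(benzyloxy)phenyl]-2-[3,4-bis(benzyloxy)phenyl]-2-methoxychroman-3-ol (C2 epimers) | Brc1cc(OCc9ccccc9)c(OCc9ccccc9)c(OCc9ccccc9)c1[C@@H]1c2ccc(OCc9ccccc9)cc2OC(OC)(c2ccc(OCc9ccccc9)c(OCc9ccccc9)c2)[C@H]1O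
F7 | step 6 | (2R,3S,4S)-7-(benzyloxy)-4-[6-bromo-2,3,4-tris(benzyloxy)phenyl]-2-[3,4-bis(benzyloxy)phenyl]chroman-3-ol | Brc1cc(OCc9ccccc9)c(OCc9ccccc9)c(OCc9ccccc9)c1[C@@H]1c2ccc(OCc9ccccc9)cc2O[C@H](c2ccc(OCc9ccccc9)c(OCc9ccccc9)c2)[C@H]1O
F8 | step 10 | 7-(benzyloxy)-2-{3,4,5-tris(benzyloxy)-2-[(2R,3S,4S)-3,7-bis(benzyloxy)-2-[3,4-bis(benzyloxy)phenyl]chroman-4-yl]phenyl}-4H-chromen-4-one (flavone) | O=c1cc(-c2cc(OCc9ccccc9)c(OCc9ccccc9)c(OCc9ccccc9)c2[C@@H]2c3ccc(OCc9ccccc9)cc3O[C@H](c3ccc(OCc9ccccc9)c(OCc9ccccc9)c3)[C@H]2OCc9ccccc9)oc2cc(OCc9ccccc9)ccc12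
F9 | step 10 | 2,3-epoxide of F8 (2,3-epoxyflavanone, epoxide configuration not controlled) | O=C1C2OC2(c2cc(OCc9ccccc9)c(OCc9ccccc9)c(OCc9ccccc9)c2[C@@H]2c3ccc(OCc9ccccc9)cc3O[C@H](c3ccc(OCc9ccccc9)c(OCc9ccccc9)c3)[C@H]2OCc9ccccc9)Oc2cc(OCc9ccccc9)ccc12
F0 | step 11 | none | none
A1 | alternative 1 | 7-(benzyloxy)-2-{3,4,5-tris(benzyloxy)-2-[(2R,3S,4S)-3,7-bis(benzyloxy)-2-[3,4-bis(benzyloxy)phenyl]chroman-4-yl]phenyl}-4H-chromen-4-one | O=c1cc(-c2cc(OCc9ccccc9)c(OCc9ccccc9)c(OCc9ccccc9)c2[C@@H]2c3ccc(OCc9ccccc9)cc3O[C@H](c3ccc(OCc9ccccc9)c(OCc9ccccc9)c3)[C@H]2OCc9ccccc9)oc2cc(OCc9ccccc9)ccc12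
A2 | alternative 1 | (2R,3S,4S)-3,7-bis(benzyloxy)-2-[3,4-bis(benzyloxy)phenyl]-4-[2,3,4-tris(benzyloxy)-6-ethynylphenyl]chromane | C#Cc1cc(OCc9ccccc9)c(OCc9ccccc9)c(OCc9ccccc9)c1[C@@H]1c2ccc(OCc9ccccc9)cc2O[C@H](c2ccc(OCc9ccccc9)c(OCc9ccccc9)c2)[C@H]1OCc9ccccc9
A3 | alternative 1 | 5-(benzyloxy)-2-iodophenol | Oc1cc(OCc9ccccc9)ccc1I
A4 | alternative 2 | (3S,4R)-5,6,7-tris(benzyloxy)-4-[4-(benzyloxy)-2-chlorophenyl]-3-{(R)-[3,4-bis(benzyloxy)phenyl](tert-butyldimethylsilyloxy)methyl}isochroman-1-one | O=C1O[C@H]([C@H](O[Si](C)(C)C(C)(C)C)c2ccc(OCc9ccccc9)c(OCc9ccccc9)c2)[C@@H](c2ccc(OCc9ccccc9)cc2Cl)c2c1cc(OCc9ccccc9)c(OCc9ccccc9)c2OCc9ccccc9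
A5 | alternative 2 | methyl 3,4,5-tris(benzyloxy)-2-[4-(benzyloxy)-2-chlorobenzyl]benzoate | COC(=O)c1cc(OCc9ccccc9)c(OCc9ccccc9)c(OCc9ccccc9)c1Cc1ccc(OCc9ccccc9)cc1Cl
A6 | alternative 2 | (R)-2-[3,4-bis(benzyloxy)phenyl]-2-(tert-butyldimethylsilyloxy)acetaldehyde | O=C[C@H](O[Si](C)(C)C(C)(C)C)c1ccc(OCc9ccccc9)c(OCc9ccccc9)c1
A7 | alternative 3 | (4S)-7-(benzyloxy)-4-[6-bromo-2,3,4-tris(benzyloxy)phenyl]chroman-2-one | Brc1cc(OCc9ccccc9)c(OCc9ccccc9)c(OCc9ccccc9)c1[C@@H]1c2ccc(OCc9ccccc9)cc2OC(=O)C1
A8 | alternative 3 | (3S)-6-(benzyloxy)-3-[6-bromo-2,3,4-tris(benzyloxy)phenyl]indan-1-one | Brc1cc(OCc9ccccc9)c(OCc9ccccc9)c(OCc9ccccc9)c1[C@@H]1c2ccc(OCc9ccccc9)cc2C(=O)C1
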